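I began from a ratio, ρ, worth 1.29 in gamma, 0.326 in alpha and 0.643 in epsilon. It is the pseudo-first-order rate constant of intermediate going to target at the partner's charge, over the rate constant of substrate going to intermediate.

| setting | gamma | alpha | epsilon |
|---|---|---|---|
| substrate | 0.80 M | 0.80 M | 0.80 M |
| partner | 3.00 M | 0.760 M | 1.50 M |
| time | 50 min | 50 min | 50 min |

    substrate → intermediate (k1 = 0.028 /min)
    partner + intermediate → target (k2 = 0.012 /M/min)
    partner → decomposition product (k3 = 9.5 × 10⁻⁵ /min)

1. which of these there is most of at the end, counted by the substrate in it, gamma (substrate / intermediate / target)
2. which of these there is most of at the end, counted by the substrate in it, alpha (substrate / intermediate / target)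
3. which of these there is most of at the end, counted by the substrate in it, epsilon (substrate / intermediate / target)
4. final amount of the leader among these, as a percentage of the substrate charged, in gamma
5. final amount of the leader among these, as a percentage of the substrate charged, in alpha
6. final amount of the leader among these, as a percentage of the substrate charged, in epsilon

The substrate's step has no partner in it, so 24.7% of the substrate stood at 50 min in gamma, alpha and epsilon alike. Intermediate and target shared the rest. Target therefore led once it passed 37.7%, half of that rest, and this mark is more than the substrate's share.

For a bound from above, I held partner at its charge, which it stays below. Two first-order steps in a row then gave target at most 46.9% in gamma, 17.9% in alpha and 30.5% in epsilon.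

For a bound from below, I took a floor for partner: the charge, less that upper target, less decomposition at the full charge. This cut ρ to 1.12 in gamma, 0.263 in alpha and 0.535 in epsilon. Target was then at least 43.5%, 14.9% and 26.7% in the same order.

Gamma's lower bound was above the mark, and the upper bounds of alpha and epsilon were below it . Taking midpoints, I committed to target at 45.2% in gamma, intermediate at 58.9% in alpha, and intermediate at 46.7% in epsilon.

The forecast gave target at 45% in gamma, intermediate at 59% in alpha and intermediate at 47% in epsilon, using “an effective constant partner level”. Its gamma yield was more than my lower bound on target and less than the upper one. Its alpha and epsilon yields were more than  my lower bounds on intermediate, which are the rest less target's upper bounds, and less than  the upper ones.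

The simulation gave target at 44.9% in gamma, intermediate at 58.9% in alpha and intermediate at 46.8% in epsilon. Target in gamma, alpha and epsilon stood at 44.9%, 16.4% and 28.5%, each more than  my lower bound on target and less than  my upper one.

In gamma, with ρ at 1.29, target led intermediate by 15 percentage points. I then took a neighbour of gamma charged with 0.75 M of partner, its substrate charge and time as in gamma. Its ρ was 0.321, less than gamma's. Its upper bound for target was 17.7%, below the mark. Its floor ρ of 0.259 gave a lower bound of 14.7%. So I expected intermediate to lead. At 50.0 min the neighbour held target at 16.2% and intermediate at 59.1%.

The numbers of this flask were chosen freely; the run is a simulation.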